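## Retrosynthetic overview

1. Target 12 ⇐ bis-silyl ether 11 by acidic fluoride desilylation; nothing else changes.
2. 11 ⇐ racemic 3-bromochroman-4-one 3 + arylzinc from bromochromene 8. The cut is the C3–C1' bond between ring C (pyranone) and ring B. One stereoconvergent Ni-catalysed arylation forms this bond and sets C3.
3. Feature used: C3–H is the only stereocenter, and it is α to the C4 carbonyl and benzylic to ring B, hence configurationally labile. It is therefore created last, from a planar C3 radical that erases the configuration of the racemic bromide, under non-basic conditions.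
4. 3 ⇐ 5,7-dihydroxychroman-4-one 1 (rings A/C bought intact; silyl enol ether, then NBS). 8 ⇐ bromosalicylaldehyde 4 + alkenyl Grignard 5 (ring D, the dimethylpyran, closed by oxa-6π electrocyclisation).
5. Ring order: A/C purchased → D (step 3) → A/C joined to B/D (step 4). No ring is closed in the key step.

Key step: step 4

Assumption: 1 and 4 are taken as catalogue compounds. If 4 had to be made, para-bromination of 2-hydroxy-6-methoxybenzaldehyde would add one step.

## Route

Step 1
Reactants: 1 5,7-dihydroxychroman-4-one
Product: 2 4,5,7-tris[(tert-butyldimethylsilyl)oxy]-2H-chromene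
Conditions: TBSOTf (3.5 equiv), Et3N (5 equiv), CH2Cl2, 0 °C to rt
Reagents that add atoms: tert-butyldimethylsilyl trifluoromethanesulfonate, CC(C)(C)[Si](C)(C)OS(=O)(=O)C(F)(F)F
Why: Silyl triflate/amine soft enolisation should silylate both phenols and convert the aryl ketone into its silyl enol ether in one operation; only C3 carries α-hydrogens, so the enol ether is regiodefined.

Step 2
Reactants: 2 4,5,7-tris[(tert-butyldimethylsilyl)oxy]-2H-chromene
Product: 3 rac-3-bromo-5,7-bis[(tert-butyldimethylsilyl)oxy]-2,3-dihydro-4H-chromen-4-one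
Conditions: NBS (1.05 equiv), THF, −78 to −20 °C; pH 7 buffer
Reagents that add atoms: N-bromosuccinimide, O=C1CCC(=O)N1Br
Why: Electrophilic bromination of a silyl enol ether; the enol ether is far more nucleophilic than the shielded bis-silyloxy arene, and the near-neutral conditions avoid base-induced loss of HBr to the chromone (the racemate is what the key step wants).

Step 3
Reactants: 4 3-bromo-6-hydroxy-2-methoxybenzaldehyde, 5 2-methylprop-1-en-1-ylmagnesium bromide
Product: 8 6-bromo-5-methoxy-2,2-dimethyl-2H-chromene, via benzylic diol 6 (not isolated), via ortho-quinone methide 7 (not isolated)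
Conditions: 5 (2.5 equiv), THF, 0 °C to rt; aq NH4Cl; crude in PhMe, PPTS (5 mol%), 80 °C
Reagents that add atoms: none
Why: Grignard addition to the salicylaldehyde (first equivalent consumed by the phenol) gives an ortho-hydroxybenzyl allylic alcohol that dehydrates to an ortho-quinone methide and closes by oxa-6π electrocyclisation, a known 2,2-dimethylchromene synthesis; the substitution pattern of 4 fixes the regiochemistry and an alkenyl Grignard should not exchange with the aryl bromide at 0 °C.

Step 4
Reactants: 3 rac-3-bromo-5,7-bis[(tert-butyldimethylsilyl)oxy]-2,3-dihydro-4H-chromen-4-one, 8 6-bromo-5-methoxy-2,2-dimethyl-2H-chromene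
Product: 11 (3R)-5,7-bis[(tert-butyldimethylsilyl)oxy]-3-(5-methoxy-2,2-dimethyl-2H-chromen-6-yl)-2,3-dihydro-4H-chromen-4-one, via arylmagnesium bromide 9 (not isolated), via arylzinc iodide 10 (not isolated)
Conditions: 8 (1.6 equiv), Mg, THF, 40 °C; ZnI2, THF, rt; then 3, NiCl2·glyme (5 mol%), Ph-pybox (6.5 mol%, single enantiomer of the appropriate handedness), glyme/THF, −30 °C; EtOH quench at −30 °C
Reagents that add atoms: none
Why: Proposed new method: a (pybox)Ni(I)–aryl species formed by transmetalation of 10 should abstract bromine from either enantiomer of 3 to give the same planar C3 α-keto radical, which is captured by the chiral Ni(II)–aryl complex, and C3–C1' reductive elimination from Ni(III) then sets C3 under ligand control, so that both enantiomers of 3 converge on (R)-11. The closest known reaction type is the Ni/pybox-catalysed asymmetric Negishi arylation of racemic acyclic α-bromo aryl ketones with arylzinc iodides at −30 °C, which gives tertiary α-aryl ketones without racemisation; the extension proposed is to a cyclic α-bromoketone with a β-aryloxy group and to an ortho-methoxy arylzinc. No ring is closed; the step joins the A/C chromanone to the B/D chromene through the C3–C1' bond. The single new stereocenter C3 is controlled by the pybox ligand alone; the route is written for whichever ligand antipode gives (R)-11, the sense of induction cannot be predicted for this substrate class and must be confirmed on the first run, and both antipodes are equally available. The step needs radical capture to outrun β-scission of the C2–O1 bond and the product to escape enolisation: in the fused ring the C2–O1 bond lies near the nodal plane of the C3 radical, and an arylzinc iodide at −30 °C is too weakly basic to deprotonate the α-aryl ketone. The chromene alkene, the aryl silyl ethers and the aryl methyl ether should be inert to the arylzinc and to the Ni(I)/Ni(III) cycle.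

Step 5
Reactants: 11 (3R)-5,7-bis[(tert-butyldimethylsilyl)oxy]-3-(5-methoxy-2,2-dimethyl-2H-chromen-6-yl)-2,3-dihydro-4H-chromen-4-one
Product: 12 (3R)-5,7-dihydroxy-3-(5-methoxy-2,2-dimethyl-2H-chromen-6-yl)-2,3-dihydro-4H-chromen-4-one
Conditions: HF·pyridine, THF/pyridine, 0 °C to rt
Reagents that add atoms: none
Why: Acid-buffered fluoride should cleave both aryl silyl ethers without forming a basic phenoxide/fluoride pair that could enolise C3, and should leave the aryl methyl ether and the chromene untouched (standard desilylation).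

## Compound list

1 | 5,7-dihydroxychroman-4-one | O=C1CCOc2cc(O)cc(O)c12 | starting material
2 | 4,5,7-tris[(tert-butyldimethylsilyl)oxy]-2H-chromene | CC(C)(C)[Si](C)(C)OC1=CCOc2cc(O[Si](C)(C)C(C)(C)C)cc(O[Si](C)(C)C(C)(C)C)c12 | intermediate
3 | rac-3-bromo-5,7-bis[(tert-butyldimethylsilyl)oxy]-2,3-dihydro-4H-chromen-4-one | O=C1C(Br)COc2cc(O[Si](C)(C)C(C)(C)C)cc(O[Si](C)(C)C(C)(C)C)c12 | intermediate
4 | 3-bromo-6-hydroxy-2-methoxybenzaldehyde | O=Cc1c(O)ccc(Br)c1OC | starting material
5 | 2-methylprop-1-en-1-ylmagnesium bromide | CC(C)=C[Mg]Br | starting material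
6 | 4-bromo-2-(1-hydroxy-3-methylbut-2-en-1-yl)-3-methoxyphenol | CC(C)=CC(O)c1c(O)ccc(Br)c1OC | intermediate
7 | 4-bromo-5-methoxy-6-(3-methylbut-2-en-1-ylidene)cyclohexa-2,4-dien-1-one | O=C1C=CC(Br)=C(OC)C1=CC=C(C)C | intermediate
8 | 6-bromo-5-methoxy-2,2-dimethyl-2H-chromene | COc1c(Br)ccc2c1C=CC(C)(C)O2 | intermediate
9 | (5-methoxy-2,2-dimethyl-2H-chromen-6-yl)magnesium bromide | COc1c([Mg]Br)ccc2c1C=CC(C)(C)O2 | intermediate
10 | (5-methoxy-2,2-dimethyl-2H-chromen-6-yl)zinc iodide | COc1c([Zn]I)ccc2c1C=CC(C)(C)O2 | intermediate
11 | (3R)-5,7-bis[(tert-butyldimethylsilyl)oxy]-3-(5-methoxy-2,2-dimethyl-2H-chromen-6-yl)-2,3-dihydro-4H-chromen-4-one | COc1c([C@@H]2COc3cc(O[Si](C)(C)C(C)(C)C)cc(O[Si](C)(C)C(C)(C)C)c3C2=O)ccc2c1C=CC(C)(C)O2 | intermediate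
12 | (3R)-5,7-dihydroxy-3-(5-methoxy-2,2-dimethyl-2H-chromen-6-yl)-2,3-dihydro-4H-chromen-4-one (CNP0118527.1) | COc1c([C@@H]2COc3cc(O)cc(O)c3C2=O)ccc2c1C=CC(C)(C)O2 | target

## Step count and risks

Total steps: 5. Longest linear sequence: 4 (1 → 2 → 3 → 11 → 12).

**Step 4** (carries the label). What may go wrong: the nickel catalyst may reduce the cyclic α-bromoketone or open ring C by β-aryloxy loss; transmetalation of the ortho-methoxy arylzinc may be slow; facial control at C3 may be insufficient. The fallback uses known chemistry, sets out from 1 and 8 and comes back at 11. Silylation of 1 (TBSCl, imidazole, DMF) should give 5,7-bis[(tert-butyldimethylsilyl)oxy]chroman-4-one F1. Palladium-catalysed α-arylation of F1 with 8 (Pd2(dba)3, XPhos, K3PO4, toluene, 80 °C), a known route from chroman-4-ones to racemic isoflavanones, should give racemic bis-silyl isoflavanone F2. Asymmetric transfer hydrogenation under dynamic kinetic resolution (RuCl[(R,R)-TsDPEN](p-cymene), HCO2H/Et3N, rt) should funnel both enantiomers of F2 through the enol to the cis-(3R,4R)-isoflavan-4-ol F3. Buffered Dess–Martin oxidation (NaHCO3, CH2Cl2, 0 °C) should then return 11 with C3 untouched.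

**Step 3.** What may go wrong: the ortho-quinone methide may oligomerise, or the acid used for dehydration may hydrate or dimerise the electron-rich chromene. The fallback sets out from 4 and comes back at 8. A Petasis borono-Mannich condensation of 4 with (2-methylprop-1-en-1-yl)boronic acid and dibenzylamine (1 equiv, dioxane, 90 °C) should give the aminophenol 4-bromo-2-[1-(dibenzylamino)-3-methylbut-2-en-1-yl]-3-methoxyphenol F4. On heating, F4 should lose the amine to the same quinone methide 7 and close to 8, with neither a Grignard reagent nor acid.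

**Step 5.** What may go wrong: fluoride- or phenoxide-mediated enolisation may erode the configuration at C3, or the hindered 5-O-silyl group may be removed incompletely. The fallback removes the deprotection step by transient protection; it sets out from 1 and comes back at 12. TMSOTf/Et3N should give 4,5,7-tris(trimethylsilyloxy)-2H-chromene F5. NBS should give rac-3-bromo-5,7-bis(trimethylsilyloxy)chroman-4-one F6, used crude. Coupling of F6 with 10 under the conditions of step 4 should give the (3R)-bis(trimethylsilyl) isoflavanone F7. Its aryl trimethylsilyl ethers should hydrolyse during a pH 4–5 citrate work-up to deliver 12 directly.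

## Further compounds

F1 | step 4 | 5,7-bis[(tert-butyldimethylsilyl)oxy]chroman-4-one | O=C1CCOc2cc(O[Si](C)(C)C(C)(C)C)cc(O[Si](C)(C)C(C)(C)C)c12
F2 | step 4 | rac-5,7-bis[(tert-butyldimethylsilyl)oxy]-3-(5-methoxy-2,2-dimethyl-2H-chromen-6-yl)-2,3-dihydro-4H-chromen-4-one | COc1c(C2COc3cc(O[Si](C)(C)C(C)(C)C)cc(O[Si](C)(C)C(C)(C)C)c3C2=O)ccc2c1C=CC(C)(C)O2
F3 | step 4 | (3R,4R)-5,7-bis[(tert-butyldimethylsilyl)oxy]-3-(5-methoxy-2,2-dimethyl-2H-chromen-6-yl)chroman-4-ol | COc1c([C@@H]2COc3cc(O[Si](C)(C)C(C)(C)C)cc(O[Si](C)(C)C(C)(C)C)c3[C@@H]2O)ccc2c1C=CC(C)(C)O2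
F4 | step 3 | 4-bromo-2-[1-(dibenzylamino)-3-methylbut-2-en-1-yl]-3-methoxyphenol | CC(C)=CC(N(Cc1ccccc1)Cc1ccccc1)c1c(O)ccc(Br)c1OC
F5 | step 5 | 4,5,7-tris(trimethylsilyloxy)-2H-chromene | C[Si](C)(C)OC1=CCOc2cc(O[Si](C)(C)C)cc(O[Si](C)(C)C)c12
F6 | step 5 | rac-3-bromo-5,7-bis(trimethylsilyloxy)-2,3-dihydro-4H-chromen-4-one | O=C1C(Br)COc2cc(O[Si](C)(C)C)cc(O[Si](C)(C)C)c12
F7 | step 5 | (3R)-3-(5-methoxy-2,2-dimethyl-2H-chromen-6-yl)-5,7-bis(trimethylsilyloxy)-2,3-dihydro-4H-chromen-4-one | COc1c([C@@H]2COc3cc(O[Si](C)(C)C)cc(O[Si](C)(C)C)c3C2=O)ccc2c1C=CC(C)(C)O2
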